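**Retrosynthetic overview**
- Last step: acidic removal of three phenol acetates from the triacetate of the target.
- Key disconnection: the C3=C4 bond of the 7-hydroxy-6,8-dimethoxycoumarin half, made by a Perkin–Oglialoro (aldol-type) condensation of (6,7-dihydroxycoumarin-3-yl)acetic acid with 2,4-dihydroxy-3,5-dimethoxybenzaldehyde. The C3–C3' bond is carried in as the CH2 of the acid.
- The acid comes from a Stobbe condensation of 2,4,5-trimethoxybenzaldehyde with dimethyl succinate, then demethylation and lactonisation.
- The aldehyde comes from 2,6-dimethoxyphenol by O-benzylation, formylation, Dakin-type oxidation, ortho-formylation and hydrogenolysis.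
- Ring order: the pyranone of the 6,7-dihydroxy half closes first (step 7), the pyranone of the dimethoxy half last (step 8).

Assumption: the target has no stereocentre and the C3–C3' axis rotates freely, so no stereocontrol is needed; only the alkene geometry of 13 and 14 matters.

**Step 1**
Reactants: 1 2,6-dimethoxyphenol
Product: 2 2-(benzyloxy)-1,3-dimethoxybenzene
Conditions: BnBr (1.1 equiv), K2CO3 (1.5 equiv), DMF, 60 °C
Reagents that add atoms: benzyl bromide, BrCc1ccccc1
Why: Williamson ether synthesis, an SN2 reaction of the phenoxide on a benzylic bromide, which masks the future 7-OH with a group distinct from the methyl ethers.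

**Step 2**
Reactants: 2 2-(benzyloxy)-1,3-dimethoxybenzene
Product: 4 3-(benzyloxy)-2,4-dimethoxybenzaldehyde, via iminium chloride 3 (not isolated)
Conditions: POCl3 (2.5 equiv), DMF, 0 to 80 °C; then ice–water, 50 °C
Reagents that add atoms: N,N-dimethylformamide, CN(C)C=O; water, O
Why: Vilsmeier–Haack formylation, in which the two flanking methoxy groups direct the electrophile to C4 (ortho to one, para to the other) while the twisted central benzyloxy group barely activates C5, as with 1,2,3-trimethoxybenzene.

**Step 3**
Reactants: 4 3-(benzyloxy)-2,4-dimethoxybenzaldehyde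
Product: 6 3-(benzyloxy)-2,4-dimethoxyphenol, via aryl formate 5 (not isolated)
Conditions: mCPBA (1.3 equiv), CH2Cl2, 0 °C to rt; then K2CO3 (cat.), MeOH, rt
Reagents that add atoms: mCPBA, O=C(OO)c1cccc(Cl)c1
Why: Baeyer–Villiger (Dakin-type) oxidation, in which the electron-rich aryl group bearing ortho and para alkoxy donors migrates in preference to hydride and the resulting formate is methanolysed.

**Step 4**
Reactants: 6 3-(benzyloxy)-2,4-dimethoxyphenol
Product: 8 4-(benzyloxy)-2-hydroxy-3,5-dimethoxybenzaldehyde, via hydroxymethyl phenol 7 (not isolated)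
Conditions: MgCl2 (1.5 equiv), Et3N (3.75 equiv), (CH2O)n (7 equiv), MeCN, reflux; then 1 M HCl
Reagents that add atoms: paraformaldehyde (as formaldehyde), C=O
Why: Casnati–Skattebøl ortho-formylation, in which the magnesium phenoxide delivers formaldehyde to the only free ortho carbon and a second formaldehyde oxidises the benzylic alkoxide by hydride transfer.

**Step 5**
Reactants: 8 4-(benzyloxy)-2-hydroxy-3,5-dimethoxybenzaldehyde
Product: 9 2,4-dihydroxy-3,5-dimethoxybenzaldehyde
Conditions: H2 (1 atm), 10% Pd/C, EtOAc, rt, stopped after 1 equiv H2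
Reagents that add atoms: none
Why: Hydrogenolysis of the benzyl aryl ether, which is much faster than reduction of the hydrogen-bonded, donor-deactivated salicylaldehyde carbonyl.

**Step 6**
Reactants: 10 2,4,5-trimethoxybenzaldehyde; 11 dimethyl succinate (1.5 equiv)
Product: 13 (E)-3-(methoxycarbonyl)-4-(2,4,5-trimethoxyphenyl)but-3-enoic acid, via paraconic ester 12 (not isolated)
Conditions: NaOMe (2 equiv), MeOH, reflux; then aq. HCl
Reagents that add atoms: none
Why: Stobbe condensation, an intermolecular aldol-type addition of the succinate enolate whose adduct lactonises to 12 and then opens irreversibly by E1cB to the carboxylate, giving the E-alkene with the aryl group trans to the ester.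

**Step 7**
Reactants: 13 (E)-3-(methoxycarbonyl)-4-(2,4,5-trimethoxyphenyl)but-3-enoic acid
Product: 15 (6,7-dihydroxy-2-oxo-2H-chromen-3-yl)acetic acid, via triphenol half-ester 14 (not isolated)
Conditions: BBr3 (6 equiv), CH2Cl2, −78 °C to rt; H2O quench; then 2 M HCl–dioxane, 80 °C, under N2
Reagents that add atoms: none
Why: BBr3 ether cleavage followed by acid-mediated E/Z equilibration (reversible protonation or bromide addition at the benzylic carbon, eased by the ortho and para oxygens), with only the Z-isomer drained by lactonisation to the coumarin as the thermodynamic sink.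

**Step 8**
Reactants: 15 (6,7-dihydroxy-2-oxo-2H-chromen-3-yl)acetic acid; 9 2,4-dihydroxy-3,5-dimethoxybenzaldehyde
Product: 18 3-(6,7-diacetoxy-2-oxo-2H-chromen-3-yl)-6,8-dimethoxy-2-oxo-2H-chromen-7-yl acetate, via diacetoxy aldehyde 16 (not isolated), via mixed anhydride 17 (not isolated)
Conditions: Ac2O (solvent), KOAc (3 equiv), 120 °C, 16 h, N2
Reagents that add atoms: acetic anhydride, CC(=O)OC(C)=O
Why: Perkin–Oglialoro condensation, in which the enolate of mixed anhydride 17 (an activated β,γ-unsaturated CH2) adds intermolecularly to aldehyde 16 in an aldol step and acetyl transfer, lactonisation and loss of acetic acid close the second pyranone, the same reaction that turns arylacetic acids and salicylaldehydes into 3-arylcoumarins.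

**Step 9**
Reactants: 18 3-(6,7-diacetoxy-2-oxo-2H-chromen-3-yl)-6,8-dimethoxy-2-oxo-2H-chromen-7-yl acetate
Product: 19 arteminorin C, 3-(6,7-dihydroxy-2-oxo-2H-chromen-3-yl)-7-hydroxy-6,8-dimethoxy-2H-chromen-2-one
Conditions: 2 M HCl, MeOH, reflux, 3 h, N2
Reagents that add atoms: none
Why: Acid-catalysed transesterification of the three aryl acetates, which leaves both lactones and the methyl ethers intact and keeps the catechol away from base and air.

**Compound list**
1 | 2,6-dimethoxyphenol | COc1cccc(OC)c1O | starting material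
2 | 2-(benzyloxy)-1,3-dimethoxybenzene | COc1cccc(OC)c1OCc1ccccc1 | intermediate
3 | N-{[3-(benzyloxy)-2,4-dimethoxyphenyl]methylidene}-N-methylmethanaminium chloride (formed in situ) | COc1ccc(C=[N+](C)C)c(OC)c1OCc1ccccc1.[Cl-] | intermediate
4 | 3-(benzyloxy)-2,4-dimethoxybenzaldehyde | COc1ccc(C=O)c(OC)c1OCc1ccccc1 | intermediate
5 | 3-(benzyloxy)-2,4-dimethoxyphenyl formate (formed in situ) | COc1ccc(OC=O)c(OC)c1OCc1ccccc1 | intermediate
6 | 3-(benzyloxy)-2,4-dimethoxyphenol | COc1ccc(O)c(OC)c1OCc1ccccc1 | intermediate
7 | 3-(benzyloxy)-6-(hydroxymethyl)-2,4-dimethoxyphenol (formed in situ as its magnesium salt) | COc1cc(CO)c(O)c(OC)c1OCc1ccccc1 | intermediate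
8 | 4-(benzyloxy)-2-hydroxy-3,5-dimethoxybenzaldehyde | COc1cc(C=O)c(O)c(OC)c1OCc1ccccc1 | intermediate
9 | 2,4-dihydroxy-3,5-dimethoxybenzaldehyde | COc1cc(C=O)c(O)c(OC)c1O | intermediate
10 | 2,4,5-trimethoxybenzaldehyde | COc1cc(OC)c(C=O)cc1OC | starting material
11 | dimethyl succinate | COC(=O)CCC(=O)OC | starting material
12 | methyl 5-oxo-2-(2,4,5-trimethoxyphenyl)oxolane-3-carboxylate (formed in situ; racemic mixture of diastereomers) | COC(=O)C1CC(=O)OC1c1cc(OC)c(OC)cc1OC | intermediate
13 | (E)-3-(methoxycarbonyl)-4-(2,4,5-trimethoxyphenyl)but-3-enoic acid | COC(=O)/C(CC(=O)O)=C/c1cc(OC)c(OC)cc1OC | intermediate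
14 | (E)-3-(methoxycarbonyl)-4-(2,4,5-trihydroxyphenyl)but-3-enoic acid (formed in situ) | COC(=O)/C(CC(=O)O)=C/c1cc(O)c(O)cc1O | intermediate
15 | (6,7-dihydroxy-2-oxo-2H-chromen-3-yl)acetic acid | O=C(O)Cc1cc2cc(O)c(O)cc2oc1=O | intermediate
16 | 2,4-diacetoxy-3,5-dimethoxybenzaldehyde (formed in situ) | COc1cc(C=O)c(OC(C)=O)c(OC)c1OC(C)=O | intermediate
17 | acetic (6,7-diacetoxy-2-oxo-2H-chromen-3-yl)acetic anhydride (formed in situ) | CC(=O)OC(=O)Cc1cc2cc(OC(C)=O)c(OC(C)=O)cc2oc1=O | intermediate
18 | 3-(6,7-diacetoxy-2-oxo-2H-chromen-3-yl)-6,8-dimethoxy-2-oxo-2H-chromen-7-yl acetate | COc1cc2cc(-c3cc4cc(OC(C)=O)c(OC(C)=O)cc4oc3=O)c(=O)oc2c(OC)c1OC(C)=O | intermediate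
19 | arteminorin C | COc1cc2cc(-c3cc4cc(O)c(O)cc4oc3=O)c(=O)oc2c(OC)c1O | target

**Step count**
Total: 9 steps. Longest linear sequence: 7 steps (steps 1–5, 8, 9); the second branch is steps 6–7.

**Steps most likely to fail, with fallbacks**

Step 2 (Vilsmeier formylation). The arene is only moderately activated, and the hindered benzyl ether may suffer from the HCl formed at 80 °C. The fallback sets out from 2 and avoids the aldehyde stage. NBS in MeCN at rt brominates 2 para to a methoxy group to give 3-(benzyloxy)-1-bromo-2,4-dimethoxybenzene F1. Palladium-catalysed hydroxylation (Pd2(dba)3, t-BuXPhos, KOH, dioxane–H2O, 100 °C) then turns the C–Br bond directly into the phenol, so the route is rejoined at 6 and compounds 3–5 are not made.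

Step 7 (demethylation, E to Z isomerisation and lactonisation in one pot). The acid equilibration may stall at the E-triphenol, or the electron-rich ring may give oligomers in hot acid. The fallback sets out from 13. BBr3 in CH2Cl2 at −78 to 0 °C with a cold aqueous work-up allows (E)-3-(methoxycarbonyl)-4-(2,4,5-trihydroxyphenyl)but-3-enoic acid 14 to be isolated. Irradiation of 14 at 365 nm in degassed MeOH then isomerises the alkene photochemically under neutral conditions, and the Z-phenol lactonises spontaneously onto the now cis methyl ester. The free CH2CO2H group cannot lactonise under these conditions, and the route is rejoined at 15. This fallback needs no compound outside the list: none F0.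

Step 8 (Perkin–Oglialoro key step). The mixed anhydride may enolise too slowly at 120 °C, or self-acylation and tar formation may compete. The fallback sets out from 15 and 9 and replaces the one-pot condensation by a directed, low-temperature intermolecular aldol addition followed by a separate cyclodehydration. Acid 15 is esterified (MeOH, cat. H2SO4, reflux) to methyl (6,7-dihydroxy-2-oxo-2H-chromen-3-yl)acetate F2 and acetylated (Ac2O, pyridine, rt) to methyl (6,7-diacetoxy-2-oxo-2H-chromen-3-yl)acetate F3. Aldehyde 9 is acetylated in the same way to give 16, isolated this time. Soft enolisation of F3 with TiCl4 and Et3N in CH2Cl2 at −78 °C and addition of 16 (−78 to 0 °C, Tanabe-type titanium aldol) gives methyl 2-(6,7-diacetoxy-2-oxo-2H-chromen-3-yl)-3-(2,4-diacetoxy-3,5-dimethoxyphenyl)-3-hydroxypropanoate F4 as a mixture of racemic diastereomers. Refluxing F4 in 2 M HCl–MeOH removes the acetates, lactonises the freed 2-OH onto the methyl ester and dehydrates the benzylic alcohol. Because the ring closes before the double bond forms, no alkene geometry problem arises, and the route comes back directly at 19.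

**Further compounds**
F1 | step 2 | 3-(benzyloxy)-1-bromo-2,4-dimethoxybenzene | COc1ccc(Br)c(OC)c1OCc1ccccc1
F0 | step 7 | none | none
F2 | step 8 | methyl (6,7-dihydroxy-2-oxo-2H-chromen-3-yl)acetate | COC(=O)Cc1cc2cc(O)c(O)cc2oc1=O
F3 | step 8 | methyl (6,7-diacetoxy-2-oxo-2H-chromen-3-yl)acetate | COC(=O)Cc1cc2cc(OC(C)=O)c(OC(C)=O)cc2oc1=O
F4 | step 8 | methyl 2-(6,7-diacetoxy-2-oxo-2H-chromen-3-yl)-3-(2,4-diacetoxy-3,5-dimethoxyphenyl)-3-hydroxypropanoate (racemic mixture of diastereomers) | COC(=O)C(c1cc2cc(OC(C)=O)c(OC(C)=O)cc2oc1=O)C(O)c1cc(OC)c(OC(C)=O)c(OC)c1OC(C)=O
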